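The oxepine ring B of the target is a coumarin pyranone plus one carbon: deleting the C2 methylene between O1 and C3 leaves a 6-substituted coumarin that already carries ring A, O1 and the cis C4=C5 alkene. The key step inserts CH2 into the lactone acyl–oxygen bond in one flask. Chloromethyllithium forms C2–C3, the adduct opens, and the freed phenoxide forms O1–C2, giving the 1-benzoxepin-3(2H)-one whose C3 carbonyl is later methylenated. The precursor is 6-(silyloxymethyl)coumarin, made from 6-methylcoumarin. A silyl ether is chosen because it neither competes for the carbenoid nor leaves from the para-phenoxide.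

Key step: step 4

Remark: the target has no stereocentre; its only stereo-element, the ring-bound cis C4=C5 alkene, is inherited from the coumarin. Ring A is the benzene ring and ring B the oxepine ring (O1, C2, C3, C4, C5, C5a, C9a). Coumarin C6, para to the ring oxygen, becomes benzoxepine C7.

Step 1
Reactants: 1 6-methylcoumarin (6-methyl-2H-chromen-2-one)
Product: 2 6-(bromomethyl)coumarin
Conditions: NBS (1.05 equiv), AIBN (cat.), PhCF3, 85 °C
Reagents that add atoms: N-bromosuccinimide, O=C1CCC(=O)N1Br
Why: Wohl–Ziegler radical bromination should take the only benzylic C–H position, since the electron-poor lactone alkene C3=C4 and the acyloxy-substituted ring A are poor partners for bromine radicals or electrophilic bromine.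

Step 2
Reactants: 2 6-(bromomethyl)coumarin
Product: 3 6-(hydroxymethyl)coumarin
Conditions: CaCO3, H2O/1,4-dioxane (1:1), reflux
Reagents that add atoms: water, O
Why: Solvolysis (nucleophilic substitution by water) of the activated benzylic bromide should proceed readily in hot aqueous dioxane, while insoluble CaCO3 removes HBr without being basic enough to keep the lactone open.

Step 3
Reactants: 3 6-(hydroxymethyl)coumarin
Product: 4 6-[(tert-butyldimethylsilyloxy)methyl]coumarin
Conditions: TBSCl, imidazole, DMF, 25 °C
Reagents that add atoms: tert-butyldimethylsilyl chloride, CC(C)(C)[Si](C)(C)Cl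
Why: Imidazole-promoted silylation of a primary alcohol is routine and leaves the lactone untouched.

Step 4
Reactants: 4 6-[(tert-butyldimethylsilyloxy)methyl]coumarin; 5 chloroiodomethane
Product: 8 7-[(tert-butyldimethylsilyloxy)methyl]-1-benzoxepin-3(2H)-one, via lithium chloromethyl hemiketal alkoxide 6 (not isolated), via lithium (Z)-chloromethyl enone phenoxide 7 (not isolated)
Conditions: ClCH2I (1.15 equiv), MeLi·LiBr (1.05 equiv, slow addition to the mixture of 4 and ClCH2I), THF, −78 °C; then −78 → 25 °C; aq. NH4Cl
Reagents that add atoms: chloroiodomethane, ClCI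
Why: Proposed new method: iodine–lithium exchange generates LiCH2Cl in the presence of 4, the carbenoid adds 1,2 to the lactone carbonyl (new C2–C3 bond) to give the cyclic tetrahedral alkoxide 6, and on warming 6 expels the phenoxide to give the (Z)-enone 7, whose phenoxide displaces chloride from the activated α-chloroketone carbon (new O1–C2 bond). The closest known reaction types are the homologation of esters and Weinreb amides to chloromethyl ketones with LiCH2Cl and the O-alkylation of phenoxides by α-haloketones, a pairing not yet shown as a one-flask ring expansion of a coumarin. Ring B closes in the 7-exo-tet mode, helped by the cis C4=C5 alkene of the coumarin, which holds the phenoxide oxygen and the CH2Cl carbon on the same side. No stereocentre is formed in 8 (the hemiketal carbon of 6 is racemic and disappears on ring opening), and the alkene geometry is locked by the ring. The step needs 1,2- over 1,4-addition and one addition instead of two: the small, hard carbenoid at −78 °C should favour carbonyl attack, it never accumulates and is limited to about one equivalent, and the chlorine-stabilised cyclic alkoxide 6 should persist until all carbenoid is consumed. The silyl ether is inert to the carbenoid and too poor a leaving group to be expelled from the para-phenoxide 7, and in THF without a dipolar cosolvent the MeI co-product should not outrun the intramolecular alkylation.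

Step 5
Reactants: 8 7-[(tert-butyldimethylsilyloxy)methyl]-1-benzoxepin-3(2H)-one
Product: 9 7-[(tert-butyldimethylsilyloxy)methyl]-3-methylene-2,3-dihydro-1-benzoxepine
Conditions: Ph3PCH3Br (1.6 equiv), KOtBu (1.5 equiv), THF, 0 °C; then 8, 0 → 25 °C
Reagents that add atoms: methyltriphenylphosphonium bromide, C[P+](c1ccccc1)(c1ccccc1)c1ccccc1.[Br-]
Why: Wittig methylenation with the non-stabilised ylide should attack the enone carbonyl 1,2 and give the exocyclic alkene directly, and the slight excess of phosphonium salt leaves no free alkoxide to isomerise the diene.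

Step 6
Reactants: 9 7-[(tert-butyldimethylsilyloxy)methyl]-3-methylene-2,3-dihydro-1-benzoxepine
Product: 10 (3-methylene-2,3-dihydro-1-benzoxepin-7-yl)methanol
Conditions: Bu4NF (1.1 equiv), THF, 0 °C; H2O
Reagents that add atoms: none
Why: Fluoride-induced desilylation, driven by the strong Si–F bond, should be selective because the aryl ether and the conjugated diene are inert to fluoride at 0 °C.

Step 7
Reactants: 10 (3-methylene-2,3-dihydro-1-benzoxepin-7-yl)methanol; 11 stearoyl chloride (octadecanoyl chloride)
Product: 12 (3-methylene-2,3-dihydro-1-benzoxepin-7-yl)methyl octadecanoate (target)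
Conditions: Et3N, DMAP (cat.), CH2Cl2, 0 → 25 °C
Reagents that add atoms: stearoyl chloride, CCCCCCCCCCCCCCCCCC(=O)Cl
Why: DMAP-catalysed nucleophilic acyl substitution of the unhindered primary alcohol by the acid chloride should be fast, with Et3N taking up HCl so that the para-alkoxybenzylic ester and the diene never meet acid.

Compound list
1 | 6-methylcoumarin (6-methyl-2H-chromen-2-one) | Cc1ccc2OC(=O)C=Cc2c1 | starting material
2 | 6-(bromomethyl)coumarin | BrCc1ccc2OC(=O)C=Cc2c1 | intermediate
3 | 6-(hydroxymethyl)coumarin | OCc1ccc2OC(=O)C=Cc2c1 | intermediate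
4 | 6-[(tert-butyldimethylsilyloxy)methyl]coumarin | CC(C)(C)[Si](C)(C)OCc1ccc2OC(=O)C=Cc2c1 | intermediate
5 | chloroiodomethane | ClCI | starting material
6 | lithium 2-(chloromethyl)-6-[(tert-butyldimethylsilyloxy)methyl]-2H-chromen-2-olate (racemic hemiketal alkoxide, not isolated) | CC(C)(C)[Si](C)(C)OCc1ccc2OC([O-])(CCl)C=Cc2c1.[Li+] | intermediate
7 | lithium 2-[(1Z)-4-chloro-3-oxobut-1-en-1-yl]-4-[(tert-butyldimethylsilyloxy)methyl]phenolate (not isolated) | CC(C)(C)[Si](C)(C)OCc1ccc([O-])c(c1)/C=C\C(=O)CCl.[Li+] | intermediate
8 | 7-[(tert-butyldimethylsilyloxy)methyl]-1-benzoxepin-3(2H)-one | CC(C)(C)[Si](C)(C)OCc1ccc2OCC(=O)C=Cc2c1 | intermediate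
9 | 7-[(tert-butyldimethylsilyloxy)methyl]-3-methylene-2,3-dihydro-1-benzoxepine | C=C1C=Cc2cc(CO[Si](C)(C)C(C)(C)C)ccc2OC1 | intermediate
10 | (3-methylene-2,3-dihydro-1-benzoxepin-7-yl)methanol | C=C1C=Cc2cc(CO)ccc2OC1 | intermediate
11 | stearoyl chloride (octadecanoyl chloride) | CCCCCCCCCCCCCCCCCC(=O)Cl | starting material
12 | (3-methylene-2,3-dihydro-1-benzoxepin-7-yl)methyl octadecanoate | C=C1C=Cc2cc(COC(=O)CCCCCCCCCCCCCCCCC)ccc2OC1 | target

Total step count: 7
Longest linear sequence: 7 steps (1 → 12)

Steps most likely to fail

Step 4. What may go wrong: early opening of the tetrahedral adduct so that a second carbenoid adds to the freed ketone, conjugate addition at C4, or loss of the cis geometry of the enone phenoxide before ring closure. The fallback builds ring B by ring-closing metathesis, a known route to this ring system, setting out from 4 and returning at 8. Ozonolysis of the lactone alkene of 4 (O3, CH2Cl2/MeOH, −78 °C; Me2S; aq. NaHCO3) should give 5-{[(tert-butyldimethylsilyl)oxy]methyl}-2-hydroxybenzaldehyde F1. Wittig methylenation with excess Ph3P=CH2 should give 4-{[(tert-butyldimethylsilyl)oxy]methyl}-2-vinylphenol F2. Opening of 3,4-epoxy-1-butene at its terminal carbon by the phenoxide (K2CO3, DMF, 70 °C) should give racemic 1-(4-{[(tert-butyldimethylsilyl)oxy]methyl}-2-vinylphenoxy)but-3-en-2-ol F3. Ring-closing metathesis with the second-generation Grubbs catalyst (H2IMes)(PCy3)Cl2Ru=CHPh in CH2Cl2 at 40 °C should close C4=C5 to racemic 7-{[(tert-butyldimethylsilyl)oxy]methyl}-2,3-dihydro-1-benzoxepin-3-ol F4. Allylic oxidation with MnO2 in CH2Cl2 should then give 8.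

Step 5. What may go wrong: enolisation of the C2 methylene by the basic ylide, followed by self-condensation, in competition with olefination. The fallback is a two-stage Peterson olefination under non-basic addition conditions, setting out from 8 and returning at 9. Addition of Me3SiCH2MgCl to 8 in the presence of anhydrous CeCl3 (THF, −78 °C) should give racemic 7-{[(tert-butyldimethylsilyl)oxy]methyl}-3-[(trimethylsilyl)methyl]-2,3-dihydro-1-benzoxepin-3-ol F5. Syn elimination of its potassium alkoxide (KH, THF, 0 → 25 °C) should then give 9.

Step 1. What may go wrong: statistical over-bromination at the benzylic carbon, leaving a mixture of mono- and dibromide that is hard to separate. The fallback drives the bromination to completion and corrects the oxidation level afterwards, setting out from 1 and returning at 3, so that step 2 is not needed. Bromination of 1 with NBS (2.3 equiv, AIBN, PhCF3, reflux) should give 6-(dibromomethyl)coumarin F6. Hydrolysis with AgNO3 in aqueous ethanol should give coumarin-6-carbaldehyde F7. Reduction of the aldehyde with NaBH4 (MeOH/THF, 0 °C), which should be much faster than attack on the coumarin, should then give 3.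

Further compounds
F1 | step 4 | 5-{[(tert-butyldimethylsilyl)oxy]methyl}-2-hydroxybenzaldehyde | CC(C)(C)[Si](C)(C)OCc1ccc(O)c(C=O)c1
F2 | step 4 | 4-{[(tert-butyldimethylsilyl)oxy]methyl}-2-vinylphenol | CC(C)(C)[Si](C)(C)OCc1ccc(O)c(C=C)c1
F3 | step 4 | 1-(4-{[(tert-butyldimethylsilyl)oxy]methyl}-2-vinylphenoxy)but-3-en-2-ol (racemic) | CC(C)(C)[Si](C)(C)OCc1ccc(OCC(O)C=C)c(C=C)c1
F4 | step 4 | 7-{[(tert-butyldimethylsilyl)oxy]methyl}-2,3-dihydro-1-benzoxepin-3-ol (racemic) | CC(C)(C)[Si](C)(C)OCc1ccc2OCC(O)C=Cc2c1
F5 | step 5 | 7-{[(tert-butyldimethylsilyl)oxy]methyl}-3-[(trimethylsilyl)methyl]-2,3-dihydro-1-benzoxepin-3-ol (racemic) | CC(C)(C)[Si](C)(C)OCc1ccc2OCC(O)(C[Si](C)(C)C)C=Cc2c1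
F6 | step 1 | 6-(dibromomethyl)coumarin | BrC(Br)c1ccc2OC(=O)C=Cc2c1
F7 | step 1 | coumarin-6-carbaldehyde (2-oxo-2H-chromene-6-carbaldehyde) | O=Cc1ccc2OC(=O)C=Cc2c1
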